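A small charge of Z rose to L within minutes in both west and north, and L then fell, so I needed two times: the life of L at the flask's temperature and the time the flask is held.

| setting | west | north | teal | violet | green | grey |
|---|---|---|---|---|---|---|
| Z | 0.035 M | 0.052 M | 0.069 M | 0.069 M | 0.069 M | 0.069 M |
| temperature | 32 °C | 49 °C | 40 °C |  | 25 °C | 55 °C |
| remark | run made earlier | run made earlier |  | at 55 °C until 3.0 min, from then on at 25 °C |  |  |
| time |  |  | 6.0 min | 6.0 min | 6.0 min | 6.0 min |

| run | time / min | L / % |
|---|---|---|
| west | 0.250 | 30 |
| west | 0.500 | 48 |
| west | 0.833 | 58 |
| west | 1.33 | 66 |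
| west | 2.00 | 64 |
| west | 4.00 | 52 |
| north | 0.167 | 65 |
| north | 0.417 | 60 |
| north | 0.833 | 34 |
| north | 1.33 | 18 |
| north | 2.00 | 8 |
| north | 2.50 | 6 |

(readings scatter by 2 percentage points)

* the flask that comes out highest in amount of L, in percent of the Z charged, or "all alike" when all lie within 1.5 percentage points (teal / violet / green / grey / all alike)
* L at the end, in percent of the Z charged, teal
* L at the end, in percent of the Z charged, violet
* L at the end, in percent of the Z charged, green
* L at the end, in percent of the Z charged, grey

I read the late fall of L as first-order decay, each reading good to 2 percentage points. West gave 0.104 /min and north 1.04 /min, so the rate constant climbs with a temperature scale of 13300 K. That put the life of L at 25 °C, the time in which L falls by a factor e, at 26.9 min. At 40 °C it came to 3.16 min, and at 55 °C to 0.451 min.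

The peak readings, 66% at 1.33 min in west and 65% at 0.167 min in north, came earlier than the hold of 6.0 min. So I took the west peak as the share reaching L and counted the hold as decay: L at the end is that share times exp(−hold/life). The ratio of hold to life was 0.223 for green, 1.90 for teal and 13.3 for grey, while violet, adding its two stretches, had 6.76. Green's ratio is the lowest, so I expected green highest, at 52.8%, with teal 9.86%, violet 0.0763% and grey <0.001%.

The forecast named green, with teal 8.5%, violet 0.02%, green 39% and grey 0%, lower than mine on green and teal, and said of grey and violet that “L is essentially destroyed”.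

The flask gave green as highest: teal 4.90%, violet 0.0339%, green 53.2%, grey 0%.

    Z + X → G (k = 0.560 /M/s, Ea = 56.0 kJ/mol)
    2 Z → X (k = 0.140 /M/s, Ea = 70.0 kJ/mol)
    L → J (k = 0.00830 /s, Ea = 94.0 kJ/mol)
    Z → L (k = 0.0630 /s, Ea = 91.0 kJ/mol)
    (constants at 40 °C)

Green had not come to rest at 6.00 min: ten times the time, 60.0 min, took its L to 0.686% and its J from 24.6% to 78.2%, while G stood at 11.9%. My life gave 7.15% for green then, more than the computed L, so the nearness of my 52.8% to the flask's 53.2% at the hold does not vouch for that life. For violet read at 25 min, starting from 0.0339%, my life gave 0.0167%, and the flask gave less, 0.00727%.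

The numbers in the tables were generated by integration for substances that don't exist.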